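## Retrosynthetic overview

1. 15-Keto-PGF2α (17) ⇐ chemoselective oxidation of the allylic C15 carbinol of (15RS)-PGF2α (16). C15 is held at the alcohol level only so that it survives the ylide that builds the C5–C6 Z-alkene (Wittig on lactol 12).
2. Lactol 12 ⇐ bicyclic ethyl acetal enone 9 by 1,2-reduction, then acetal hydrolysis and desilylation.
3. Enone 9 ⇐ iodoacetal 8 + (E)-β-chlorovinyl ketone 3 by a new nickel-catalysed radical cyclisation/acylvinylation cascade. It forms C7–C8 and C12–C13, closes ring B and sets C8 and C12.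
4. Iodoacetal 8 ⇐ commercial (1R,4S)-cis-4-acetoxycyclopent-2-en-1-ol (4, source of C9 and C11) + ethyl vinyl ether; 3 ⇐ hexanoyl chloride + acetylene.
5. Ring order: ring A (cyclopentane) is bought intact in 4; ring B (tetrahydrofuran acetal) is formed in step 5 and opened again in step 8.

Assumption: positions are given in prostaglandin numbering (C1 = carboxyl carbon, C8 and C12 = ring carbons bearing the chains, C9 and C11 = ring carbinols); the acetal carbon (8–12) and C15 (10–12, 15, 16) are carried as epimer mixtures because both centres are erased before the target.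

## Route

Step 1
Reactants: 1 hexanoyl chloride; 2 acetylene
Product: 3 (E)-1-chlorooct-1-en-3-one
Conditions: AlCl3 (1.1 equiv), acetylene stream, CH2Cl2, 0 °C; then ice/aq. HCl
Reagents that add atoms: none
Why: Friedel–Crafts-type (Kondakov) acylation of acetylene: the acylium ion adds to the alkyne, chloride caps the vinyl cation, and the β-chlorovinyl ketone settles as the conjugated E isomer under the acidic conditions.

Step 2
Reactants: 4 (1R,4S)-cis-4-acetoxycyclopent-2-en-1-ol
Product: 5 (1S,4R)-4-[(tert-butyldimethylsilyl)oxy]cyclopent-2-en-1-yl acetate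
Conditions: TBSCl, imidazole, DMF, 0 °C → rt
Reagents that add atoms: tert-butyldimethylsilyl chloride (TBSCl), CC(C)(C)[Si](C)(C)Cl
Why: Imidazole-promoted silyl ether formation at the only free hydroxyl (future C11–O); no stereocentre is touched, so the bought configuration fixes C9 and C11.

Step 3
Reactants: 5 (1S,4R)-4-[(tert-butyldimethylsilyl)oxy]cyclopent-2-en-1-yl acetate
Product: 6 (1S,4R)-4-[(tert-butyldimethylsilyl)oxy]cyclopent-2-en-1-ol
Conditions: K2CO3 (0.2 equiv), MeOH, 0 °C
Reagents that add atoms: none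
Why: Carbonate-catalysed transesterification (methanolysis) removes the acetate while the secondary silyl ether is stable, freeing the future C9 hydroxyl without touching a stereocentre.

Step 4
Reactants: 6 (1S,4R)-4-[(tert-butyldimethylsilyl)oxy]cyclopent-2-en-1-ol; 7 ethyl vinyl ether
Product: 8 tert-butyl{[(1R,4S)-4-(1-ethoxy-2-iodoethoxy)cyclopent-2-en-1-yl]oxy}dimethylsilane (both acetal epimers)
Conditions: NIS, ethyl vinyl ether (3 equiv), CH2Cl2, −40 → −20 °C
Reagents that add atoms: N-iodosuccinimide (NIS), O=C1CCC(=O)N1I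
Why: Ueno–Stork haloacetalisation: NIS iodinates the electron-rich vinyl ether and the allylic alcohol traps the oxocarbenium ion; the new acetal centre forms unselectively and is erased in step 7.

Step 5
Reactants: 8 tert-butyl{[(1R,4S)-4-(1-ethoxy-2-iodoethoxy)cyclopent-2-en-1-yl]oxy}dimethylsilane; 3 (E)-1-chlorooct-1-en-3-one
Product: 9 (E)-1-[(3aR,4R,5R,6aS)-5-[(tert-butyldimethylsilyl)oxy]-2-ethoxyhexahydro-2H-cyclopenta[b]furan-4-yl]oct-1-en-3-one (both epimers at the acetal carbon C2)
Conditions: NiBr2(dme) (10 mol %; dme = 1,2-dimethoxyethane), 4,4'-di-tert-butyl-2,2'-bipyridine (12 mol %), Mn powder (3 equiv), 3 (2 equiv, slow addition), DMA, 25 °C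
Reagents that add atoms: none
Why: Proposed new method: a nickel-catalysed reductive radical cyclisation/vinylogous acylation cascade. Zerovalent nickel–bipyridine inserts into the carbon–chlorine bond of 3 (a vinylogous acid chloride) to give a divalent (E)-acylvinyl nickel chloride, and a monovalent nickel halide abstracts iodine from 8. The primary radical closes 5-exo-trig onto C8 faster than it can meet nickel, and the two-atom O–C tether from the C9 oxygen enforces the cis ring fusion, which sets C8. The C12 radical is then captured by the acylvinyl nickel species on the convex face, anti to both the new ring bond at C8 and the C11 silyloxy group. Reductive elimination from trivalent nickel forms C12–C13 with retention of the E geometry, which sets C12 trans to both neighbours, and Mn returns nickel to the zerovalent state. Direct radical addition to 3 followed by loss of a chlorine atom would converge on the same enone. The closest known reaction types are nickel-catalysed reductive cross-electrophile coupling of alkyl iodides with alkenyl halides and with acid chlorides, nickel-catalysed cyclisation/cross-coupling of haloacetals, and tin-mediated radical cyclisation/trapping of such iodoacetals with β-stannyl enones.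

Step 6
Reactants: 9 (E)-1-[(3aR,4R,5R,6aS)-5-[(tert-butyldimethylsilyl)oxy]-2-ethoxyhexahydro-2H-cyclopenta[b]furan-4-yl]oct-1-en-3-one
Product: 10 (E)-1-[(3aR,4R,5R,6aS)-5-[(tert-butyldimethylsilyl)oxy]-2-ethoxyhexahydro-2H-cyclopenta[b]furan-4-yl]oct-1-en-3-ol (both C15 epimers)
Conditions: NaBH4, CeCl3·7H2O (0.5 equiv), MeOH, −40 °C
Reagents that add atoms: none
Why: Luche reduction delivers hydride 1,2 to the enone without conjugate reduction; both C15 epimers are acceptable because step 9 returns C15 to the ketone, and the alcohol level shields C15 from the ylide in step 8.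

Step 7
Reactants: 10 (E)-1-[(3aR,4R,5R,6aS)-5-[(tert-butyldimethylsilyl)oxy]-2-ethoxyhexahydro-2H-cyclopenta[b]furan-4-yl]oct-1-en-3-ol
Product: 12 (3aR,4R,5R,6aS)-4-[(E)-3-hydroxyoct-1-enyl]hexahydro-2H-cyclopenta[b]furan-2,5-diol (lactol triol; anomers; both C15 epimers), via silyl lactol 11 (not isolated)
Conditions: 1 M aq. HCl/THF (1:2), rt, 16 h
Reagents that add atoms: water, O
Why: Acid-catalysed hydrolysis of the 2-ethoxytetrahydrofuran acetal (fast) is followed in the same pot by acidic cleavage of the secondary silyl ether (slower); no ring stereocentre is epimerisable under these conditions.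

Step 8
Reactants: 12 (3aR,4R,5R,6aS)-4-[(E)-3-hydroxyoct-1-enyl]hexahydro-2H-cyclopenta[b]furan-2,5-diol; 13 (4-carboxybutyl)triphenylphosphonium bromide
Product: 16 (5Z,13E,15RS)-9α,11α,15-trihydroxyprosta-5,13-dien-1-oic acid (PGF2α together with its 15-epimer), via phosphorus ylide 14 (not isolated), via hydroxy aldehyde 15 (not isolated)
Conditions: 13 (5 equiv), KOtBu (10 equiv), THF, 0 °C → rt; then aq. citric acid
Reagents that add atoms: none
Why: Wittig olefination: excess base opens the lactol to the alkoxide aldehyde, and the non-stabilised ylide reacts through the kinetic cis-oxaphosphetane to give the C5–C6 Z-alkene; the aldehyde α-carbon (C7) is a CH2, so no stereocentre can epimerise.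

Step 9
Reactants: 16 (5Z,13E,15RS)-9α,11α,15-trihydroxyprosta-5,13-dien-1-oic acid
Product: 17 15-keto-PGF2α, (5Z,13E)-9α,11α-dihydroxy-15-oxoprosta-5,13-dien-1-oic acid
Conditions: DDQ (1.3 equiv), 1,4-dioxane, rt
Reagents that add atoms: none
Why: DDQ dehydrogenation (hydride abstraction) occurs only at the alkene-activated C15 carbinol, leaving the saturated C9 and C11 alcohols, the Z-alkene and the acid untouched, and both C15 epimers converge on the E-enone.

## Compound list

1 | hexanoyl chloride | CCCCCC(=O)Cl | starting material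
2 | acetylene | C#C | starting material
3 | (E)-1-chlorooct-1-en-3-one | CCCCCC(=O)/C=C/Cl | intermediate
4 | (1R,4S)-cis-4-acetoxycyclopent-2-en-1-ol | C1=C[C@@H](OC(C)=O)C[C@H]1O | starting material
5 | (1S,4R)-4-[(tert-butyldimethylsilyl)oxy]cyclopent-2-en-1-yl acetate | C1=C[C@@H](OC(C)=O)C[C@H]1O[Si](C)(C)C(C)(C)C | intermediate
6 | (1S,4R)-4-[(tert-butyldimethylsilyl)oxy]cyclopent-2-en-1-ol | C1=C[C@@H](O)C[C@H]1O[Si](C)(C)C(C)(C)C | intermediate
7 | ethyl vinyl ether | C=COCC | starting material
8 | tert-butyl{[(1R,4S)-4-(1-ethoxy-2-iodoethoxy)cyclopent-2-en-1-yl]oxy}dimethylsilane (acetal epimers) | C1=C[C@@H](OC(OCC)CI)C[C@H]1O[Si](C)(C)C(C)(C)C | intermediate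
9 | (E)-1-[(3aR,4R,5R,6aS)-5-[(tert-butyldimethylsilyl)oxy]-2-ethoxyhexahydro-2H-cyclopenta[b]furan-4-yl]oct-1-en-3-one (C2 epimers) | CCCCCC(=O)/C=C/[C@@H]1[C@@H](CC(OCC)O2)[C@@H]2C[C@H]1O[Si](C)(C)C(C)(C)C | intermediate
10 | (E)-1-[(3aR,4R,5R,6aS)-5-[(tert-butyldimethylsilyl)oxy]-2-ethoxyhexahydro-2H-cyclopenta[b]furan-4-yl]oct-1-en-3-ol (C2 and C15 epimers) | CCCCCC(O)/C=C/[C@@H]1[C@@H](CC(OCC)O2)[C@@H]2C[C@H]1O[Si](C)(C)C(C)(C)C | intermediate
11 | silyl lactol: (3aR,4R,5R,6aS)-5-[(tert-butyldimethylsilyl)oxy]-4-[(E)-3-hydroxyoct-1-enyl]hexahydro-2H-cyclopenta[b]furan-2-ol | CCCCCC(O)/C=C/[C@@H]1[C@@H](CC(O)O2)[C@@H]2C[C@H]1O[Si](C)(C)C(C)(C)C | intermediate (not isolated)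
12 | lactol triol: (3aR,4R,5R,6aS)-4-[(E)-3-hydroxyoct-1-enyl]hexahydro-2H-cyclopenta[b]furan-2,5-diol | CCCCCC(O)/C=C/[C@@H]1[C@@H](CC(O)O2)[C@@H]2C[C@H]1O | intermediate
13 | (4-carboxybutyl)triphenylphosphonium bromide | OC(=O)CCCC[P+](c1ccccc1)(c1ccccc1)c1ccccc1.[Br-] | starting material
14 | phosphorus ylide: potassium 5-(triphenylphosphoranylidene)pentanoate | [K+].[O-]C(=O)CCCC=P(c1ccccc1)(c1ccccc1)c1ccccc1 | intermediate (not isolated)
15 | hydroxy aldehyde: 2-[(1R,2R,3R,5S)-3,5-dihydroxy-2-[(E)-3-hydroxyoct-1-enyl]cyclopentyl]acetaldehyde | CCCCCC(O)/C=C/[C@@H]1[C@@H](CC=O)[C@@H](O)C[C@H]1O | intermediate (not isolated)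
16 | (5Z,13E,15RS)-9α,11α,15-trihydroxyprosta-5,13-dien-1-oic acid (PGF2α and 15-epi-PGF2α) | CCCCCC(O)/C=C/[C@@H]1[C@@H](C/C=C\CCCC(=O)O)[C@@H](O)C[C@H]1O | intermediate
17 | 15-keto-PGF2α: (Z)-7-[(1R,2R,3R,5S)-3,5-dihydroxy-2-[(E)-3-oxooct-1-enyl]cyclopentyl]hept-5-enoic acid | CCCCCC(=O)/C=C/[C@@H]1[C@@H](C/C=C\CCCC(=O)O)[C@@H](O)C[C@H]1O | target

## Step count and risk

Total steps: 9. Longest linear sequence: 8 steps (4 → 17, steps 2–9); step 1 is a one-step side branch.

Steps most likely to fail:

**Step 5 (the proposed new cascade).** Risks are reductive dimerisation of 3, capture of the primary radical before cyclisation, and nickel-mediated reduction of the product enone. The fallback uses known tin chemistry; it sets out from 8 and comes back at 9. Commercial oct-1-yn-3-ol is hydrostannylated (Bu3SnH, AIBN cat., 80 °C) to (E)-1-(tributylstannyl)oct-1-en-3-ol F1, which MnO2 in CH2Cl2 oxidises to (E)-1-(tributylstannyl)oct-1-en-3-one F2. Heating 8 with F2 (2 equiv) and AIBN (0.2 equiv) in toluene at 110 °C runs the established tributyltin radical chain: iodine abstraction, 5-exo cyclisation, addition of the C12 radical to the β-stannyl enone and β-loss of the stannyl radical. This gives 9 with the same trans,trans arrangement.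

**Step 8 (Wittig on the unprotected lactol triol).** Three free hydroxyls consume base and can give a poorly soluble polyalkoxide and low conversion. The fallback replaces the protecting-group-free endgame by a fully silyl-protected one; it sets out from 10 and comes back at 16. Compound 10 is silylated at C15 (TBSCl, imidazole, DMF) to the 11,15-bis-O-TBS ethyl acetal F3. Brief mild hydrolysis (AcOH/THF/H2O, rt) opens only the acetal to the 11,15-bis-O-TBS lactol F4. This reacts through its open form, 2-[(1R,2R,3R,5S)-5-hydroxy-3-(TBS-oxy)-2-[(E)-3-(TBS-oxy)oct-1-enyl]cyclopentyl]acetaldehyde F5, with ylide 14 (from 13 and KOtBu, THF) to give 11,15-bis-O-TBS-(15RS)-PGF2α F6. Aqueous HCl/THF then removes both silyl groups to give 16.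

**Step 9 (chemoselective DDQ oxidation).** Risks are incomplete conversion of one C15 epimer or over-oxidation during a long reaction on the free triol acid. The fallback replaces chemoselective oxidation by protect–oxidise–release; it sets out from 16 and comes back at 17. Compound 16 is condensed with butylboronic acid (CH2Cl2, MgSO4, rt), which bridges only the cis-9,11-diol, to give (15RS)-PGF2α 9,11-O-butylboronate F7. The lone free C15 hydroxyl is oxidised with Dess–Martin periodinane (CH2Cl2, 0 °C) to 15-keto-PGF2α 9,11-O-butylboronate F8. Stirring with aqueous methanol hydrolyses the boronate and releases 17.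

## Further compounds

F1 | step 5 | (E)-1-(tributylstannyl)oct-1-en-3-ol | CCCCCC(O)/C=C/[Sn](CCCC)(CCCC)CCCC
F2 | step 5 | (E)-1-(tributylstannyl)oct-1-en-3-one | CCCCCC(=O)/C=C/[Sn](CCCC)(CCCC)CCCC
F3 | step 8 | 11,15-bis-O-TBS ethyl acetal (15-O-silyl ether of 10; C2 and C15 epimers) | CCCCCC(O[Si](C)(C)C(C)(C)C)/C=C/[C@@H]1[C@@H](CC(OCC)O2)[C@@H]2C[C@H]1O[Si](C)(C)C(C)(C)C
F4 | step 8 | 11,15-bis-O-TBS lactol: (3aR,4R,5R,6aS)-5-(TBS-oxy)-4-[(E)-3-(TBS-oxy)oct-1-enyl]hexahydro-2H-cyclopenta[b]furan-2-ol | CCCCCC(O[Si](C)(C)C(C)(C)C)/C=C/[C@@H]1[C@@H](CC(O)O2)[C@@H]2C[C@H]1O[Si](C)(C)C(C)(C)C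
F5 | step 8 | 2-[(1R,2R,3R,5S)-5-hydroxy-3-(TBS-oxy)-2-[(E)-3-(TBS-oxy)oct-1-enyl]cyclopentyl]acetaldehyde | CCCCCC(O[Si](C)(C)C(C)(C)C)/C=C/[C@@H]1[C@@H](CC=O)[C@@H](O)C[C@H]1O[Si](C)(C)C(C)(C)C
F6 | step 8 | 11,15-bis-O-TBS-(15RS)-PGF2α | CCCCCC(O[Si](C)(C)C(C)(C)C)/C=C/[C@@H]1[C@@H](C/C=C\CCCC(=O)O)[C@@H](O)C[C@H]1O[Si](C)(C)C(C)(C)C
F7 | step 9 | (15RS)-PGF2α 9,11-O-butylboronate | CCCCCC(O)/C=C/[C@@H]1[C@@H](C/C=C\CCCC(=O)O)[C@@H]2C[C@H]1OB(CCCC)O2
F8 | step 9 | 15-keto-PGF2α 9,11-O-butylboronate | CCCCCC(=O)/C=C/[C@@H]1[C@@H](C/C=C\CCCC(=O)O)[C@@H]2C[C@H]1OB(CCCC)O2
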